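The midnight run reads 0.495 M at 35 min from 1.00 M of starting material, and the noon run, with twice that charge, reads twice that product at the same time. These last readings follow the charge, so I follow one molecule of starting material.

| flask | starting material | catalyst | time |
|---|---|---|---|
| midnight | 1.00 M | 0.0100 M |  |
| dusk | 1.00 M | 0.0150 M |  |
| noon | 2.00 M | 0.0100 M |  |
| autumn | 0.330 M | 0.00500 M | 35 min |

| run | time / min | [product] / M |
|---|---|---|
| midnight run | 1.3 | 0.076 |
| midnight run | 3.8 | 0.181 |
| midnight run | 7.3 | 0.266 |
| midnight run | 12 | 0.372 |
| midnight run | 16 | 0.406 |
| midnight run | 22 | 0.443 |
| midnight run | 28 | 0.477 |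
| midnight run | 35 | 0.495 |
| dusk run | 1.3 | 0.100 |
| dusk run | 3.8 | 0.255 |
| dusk run | 7.3 | 0.369 |
| dusk run | 12 | 0.481 |
| dusk run | 16 | 0.531 |
| dusk run | 22 | 0.562 |
| dusk run | 28 | 0.592 |
| dusk run | 35 | 0.589 |
| noon run | 1.3 | 0.139 |
| noon run | 3.8 | 0.343 |
| noon run | 7.3 | 0.544 |
| noon run | 12 | 0.744 |
| noon run | 16 | 0.813 |
| noon run | 22 | 0.919 |
| noon run | 28 | 0.958 |
| noon run | 35 | 0.986 |

(each reading ± 0.008 M)

1. reaction order in [starting material] at the outset, round the charge of the midnight run, defined at two percent of the starting material turned into product (one fixed amount of product, the same in the runs compared)
2. reaction order in [catalyst] at the outset, round the charge of the midnight run, defined at two percent of the starting material turned into product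
3. product in the autumn run at 35 min, as a share of the starting material charged
4. which of these the readings show (nothing beyond the main steps / the catalyst dies in pairs / the substrate is lost by itself / the substrate pairs with itself / a little impurity takes part of the catalyst at once / the substrate kills the catalyst)

- Overall: starting material -> product, with catalyst as catalyst.
- Constant volume, constant temperature.
- An order is taken over about fifteen percent of the charge, up and down.

Suppose a molecule has a fork. It meets catalyst with constant a·c(catalyst), a pseudo-first-order constant, or it is lost by itself with constant b. Then, with catalyst unchanged:

odds = a·c(catalyst)/b = product made / starting material lost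

λ = a·c(catalyst) + b

product/charge = [odds/(1 + odds)] · (1 − exp(−λt))

Treating the last reading as the end of the run, the midnight run gives fork odds, the selectivity of the fork, of 0.980. The dusk run's give 1.43. That is a ratio of 1.46 against a catalyst ratio of 1.50. A catalyst dying at first order, in a step of first order in starting material, needs the logarithm of the unturned fraction at the end to scale with catalyst instead, and that ratio reads 1.30. The odds ratio stands closer to the catalyst ratio than this one does, so I answer that the starting material is lost by itself, with order one in starting material and in catalyst.

The midnight reading at 7.3 min gives:

λ = 0.106 /min

b = 0.0533 /min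

The autumn run has half the midnight catalyst, so:

a·c(catalyst) = 0.0261 /min

λ = 0.0795 /min

share = 32.9%

product at 35 min = 30.9% of the charge

The forecast differs from my reckoning. It gives orders of 0.93 and 0.95, 34.5%, and the catalyst dies in pairs, starting from “Each run stalls, so the catalyst is dying”.

The flask gives orders of 1.0 and 1.0, 31.7%, and the substrate is lost by itself. The forecast's orders and value stand within their margins; it parts from the flask on the last question.

    catalyst + starting material → product + catalyst (5.478 /M/min)
    starting material → decomposed substrate (0.05406 /min)

In the autumn run, catalyst stayed at 0.00500 M while the catalysed step ran at 0.0274 /min and decomposition at 0.0541 /min, twice as fast, so the fork odds were 0.507. By 35 min, 5.78% of the autumn charge remained as starting material, 62.5% was decomposed substrate, and 31.7% was product. In the dusk run, the midnight odds scaled by catalyst become 1.47 and give 48.8% of the charge at 13.0 min, the time that run reaches half.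

All runs stem from a simulated flask on assumed constants, noise included.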